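In a one-step world the target is a single arrow out of the dissolved starting material, and a flask whose starting material stands near 12.2% after 8.00 h goes on making target at a constant rate. Saturday's run is this same flask, followed so far.

the same everywhere: solid substrate 0.079 M; coupling partner 0.118 M; free catalyst 7.9 mM
- Saturday's: second substrate 0.079 M; the very flask that is asked about, followed so far
- flask: second substrate 0.0790 M; time 25 h

Saturday's run (percent of the solid substrate charged)

| time / h | target / % | starting material / % |
|---|---|---|
| 1.50 | 0 | 5.8 |
| 3.00 | 0.2 | 9.1 |
| 5.00 | 1.5 | 11.0 |
| 6.00 | 2.0 | 12.0 |
| 8.00 | 3.0 | 12.2 |

(standard deviation of a reading: 0.3 percentage points)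

- given per volume of solution although it is solid: solid substrate
- at the start none of the solid substrate is in solution
- starting material means what is dissolved; the solid is not counted in it

1. amount of target in the flask at 25 h, in percent of the solid substrate charged
2. amount of starting material in the flask at 25 h, in percent of the solid substrate charged
3. amount of solid substrate in the flask at 25 h, in percent of the solid substrate charged (only what is still solid)

Two chemists dispute this flask, and both count catalyst turnovers. One turnover on target, the catalyst charge over the solid charge, is worth 10.0% of target. Saturday's target went from 1.5% to 3.0% between 5.00 h and 8.00 h, so the rate read there, a turnover frequency, is 0.0500 /h.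

The first chemist keeps that rate to the asked time and counts 1.15 turnovers, or 11.5%. Her forecast, after a small allowance for slowing, is 11% of target, 12.7% of starting material and 76% of solid, “as expected for a reaction fed by a saturated solution”.

The second chemist, whose reckoning is mine, differs. Second substrate, charged at ten times the catalyst, takes its turns on the same catalyst, and as it runs down the rate on target should rise. So I take the count of 1.15 as too low, and I commit to more target than that.

The flask gives 14.2% of target, 12.5% of starting material and 68.3% of solid, beside 4.84% of dormant form. That is 1.42 turnovers, above the first chemist's count, though the forecast's target stays within its margin. At 12.5 h the steady count still stands close, giving 5.25% against 5.56% in the flask. From there to the asked time the rate is on average 0.0692 /h, while catalyst intermediate B falls from 25.0% to 11.2% of the catalyst.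

    second substrate + free catalyst ⇌ catalyst intermediate B (K = 17.5 /M, k = 296 /M/h)
    coupling partner + catalyst intermediate B → free catalyst + second product (k = 17.7 /M/h)
    starting material + free catalyst ⇌ catalyst intermediate A (K = 22.7 /M, k = 9.11 /M/h)
    solid substrate ⇌ starting material, rate k4*(cs4 - [starting material]) while solid is left; crystals form when [starting material] > cs4 (solubility = 12.0 mM, k = 0.331 /h)
    coupling partner + catalyst intermediate A → free catalyst + target (k = 153 /M/h)
    starting material ⇌ dormant form (K = 1.09, k = 0.0211 /h)

The neighbouring flask holds 0.032 M of free catalyst and is otherwise charged alike, so one turnover there is worth 40.5% of target. At this flask's count, that neighbouring flask would show 57.5%. It gives 44.8%, which is 1.11 turnovers, fewer per catalyst than in this flask. The neighbouring flask has 9.14% of starting material in solution, against 12.5% in this flask.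

All runs were computed with made-up constants, and the scatter is random.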